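The route rests on cutting the bond between the quaternary cyclopentane carbon C1 (azulene numbering) and the first side-chain CH2. C1 bears CH2OH, so it is a β-hydroxy quaternary carbon, the retron of a reductively opened spiro-oxirane. The (Z)-butenediol terminus is a reduced butenolide. In one operation Ti(III) opens spiro-epoxide 15 to the tertiary C1 radical. This radical adds 1,6 to 4-vinylbutenolide 19 on the convex face of the cis-fused, C3a–C5 lactone-bridged cyclopentane/cycloheptane core, anti to C2-CH3 and C8. The step sets C1, frees the CH2OH and installs all six side-chain carbons with ring-locked Z geometry. The precursor is a C14 tricyclic epoxy-lactone, and either epoxide epimer serves.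

Key step: step 13

Remark on numbering: azulene numbering is used for all bicyclic and tricyclic compounds: C1 (quaternary in the target), C2 (CHCH3), C3 (CH2), C3a (quaternary, carries the carboxyl carbon), C4 (CH2), C5 (C(CH3)O), C6–C8 (CH2), C8a (CH).
Assumption: in step 3 the antipode of the phase-transfer catalyst that sends the electrophile to the enolate face cis to the ring methyl is used; (S,S) is written.

Step 1
Reactants: 1 (3R)-3-methylhexanedioic acid [(R)-3-methyladipic acid]
Product: 2 di-tert-butyl (3R)-3-methylhexanedioate
Conditions: isobutene (excess), cat. H2SO4, CH2Cl2, sealed flask, rt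
Reagents that add atoms: isobutene C=C(C)C
Why: Acid-catalysed addition of both carboxylic acids to isobutene (tert-butyl cation capture) should esterify without touching the stereocentre, which later becomes C2, and the bulky esters serve steps 2, 3 and 7.

Step 2
Reactants: 2 di-tert-butyl (3R)-3-methylhexanedioate
Product: 3 tert-butyl (4R)-4-methyl-2-oxocyclopentane-1-carboxylate (C1 mobile, keto/enol)
Conditions: KOtBu (1.2 equiv), toluene, 80 °C; AcOH quench
Reagents that add atoms: none
Why: A reversible Dieckmann condensation should drain to the 4-methyl regioisomer, because its stabilised enolate has no vicinal methyl/ester repulsion, and the methyl-bearing stereocentre is not enolisable.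

Step 3
Reactants: 3 tert-butyl (4R)-4-methyl-2-oxocyclopentane-1-carboxylate; 4 3-bromo-2-methylprop-1-ene (methallyl bromide)
Product: 5 tert-butyl (1S,4R)-4-methyl-1-(2-methylprop-2-enyl)-2-oxocyclopentane-1-carboxylate (methallyl cis to ring methyl)
Conditions: 4 (1.3 equiv), (S,S)-binaphthyl-derived N-spiro quaternary ammonium bromide with 3,4,5-trifluorophenyl groups (2 mol %), sat. aq K2CO3, toluene, −20 °C
Reagents that add atoms: none
Why: In this asymmetric phase-transfer C-alkylation of a cyclic β-keto ester, the chiral ammonium enolate ion pair should shield one face and override the weak 1,3-bias of the remote methyl, setting the quaternary centre (later C3a); the minor epimer is a separable diastereomer, so enantiopurity rests on the chiral pool.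

Step 4
Reactants: 5 tert-butyl (1S,4R)-4-methyl-1-(2-methylprop-2-enyl)-2-oxocyclopentane-1-carboxylate
Product: 6 tert-butyl (1S,4R)-4-methyl-1-(2-methylprop-2-enyl)-2-(trifluoromethylsulfonyloxy)cyclopent-2-ene-1-carboxylate
Conditions: KHMDS, THF, −78 °C; PhNTf2, −78 → 0 °C; aq NH4Cl
Reagents that add atoms: N-phenylbis(trifluoromethanesulfonimide) O=S(=O)(N(c1ccccc1)S(=O)(=O)C(F)(F)F)C(F)(F)F
Why: Only the CH2 flank of the ketone carries enolisable hydrogens, so deprotonation and O-sulfonylation (enol triflate formation) should give a single regioisomer without disturbing either stereocentre.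

Step 5
Reactants: 6 enol triflate; 7 but-3-enylmagnesium bromide
Product: 8 tert-butyl (1S,4R)-2-(but-3-enyl)-4-methyl-1-(2-methylprop-2-enyl)cyclopent-2-ene-1-carboxylate
Conditions: 7 (1.5 equiv), Fe(acac)3 (5 mol %), THF/NMP, −30 °C
Reagents that add atoms: none
Why: Iron-catalysed Kumada-type coupling of an alkenyl triflate with a primary alkyl Grignard reagent is fast at low temperature, so the tert-butyl ester and the alkenes should survive and β-hydride loss should not interfere.

Step 6
Reactants: 8 tert-butyl (1S,4R)-2-(but-3-enyl)-4-methyl-1-(2-methylprop-2-enyl)cyclopent-2-ene-1-carboxylate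
Product: 9 tert-butyl (2R,3aS)-2,5-dimethyl-3,4,7,8-tetrahydroazulene-3a(2H)-carboxylate
Conditions: Grubbs second-generation catalyst (5 mol %), CH2Cl2 (2 mM), reflux
Reagents that add atoms: none
Why: In this ring-closing metathesis, ruthenium should load on the monosubstituted butenyl alkene and close onto the 1,1-disubstituted methallyl alkene to give the trisubstituted C5=C6 cycloheptene, while the trisubstituted cyclopentene alkene stays inert.

Step 7
Reactants: 9 tert-butyl (2R,3aS)-2,5-dimethyl-3,4,7,8-tetrahydroazulene-3a(2H)-carboxylate
Product: 11 (2R,3aS,5S)-5-hydroxy-2,5-dimethyl-2,3,4,5,6,7,8-heptahydroazulene-3a-carboxylic acid 3a,5-lactone (C1=C8a alkene), via free acid 10 (not isolated)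
Conditions: TFA/CH2Cl2 1:2, 0 °C → rt
Reagents that add atoms: none
Why: Acidolysis of the tert-butyl ester followed by Markovnikov protolactonisation of the γ,δ-unsaturated acid should set C5 through the tether, since the C3a carboxyl reaches only one face of the C5 cation; the C1=C8a alkene should be spared because its protonation would place a cation next to the carboxyl-bearing quaternary carbon with no lactone outlet.

Step 8
Reactants: 11 tricyclic ene-lactone
Product: 13 (1S,2R,3aS,5S,8aS)-1,5-dihydroxy-2,5-dimethyldecahydroazulene-3a-carboxylic acid 3a,5-lactone, via alkylborane 12 (not isolated)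
Conditions: BH3·THF (2 equiv), THF, 0 °C → rt; 30 % H2O2, aq NaOH, 0 °C
Reagents that add atoms: hydrogen peroxide OO
Why: In this hydroboration–oxidation, boron should go to the less substituted C1 and the syn addition should occur on the convex face opposite C2-CH3 and C4, placing H-8a cis to the lactone carbonyl (cis ring fusion); the C1 carbinol centre is erased in step 9.

Step 9
Reactants: 13 secondary alcohol
Product: 14 (2R,3aS,5S,8aS)-5-hydroxy-2,5-dimethyl-1-oxodecahydroazulene-3a-carboxylic acid 3a,5-lactone
Conditions: Dess–Martin periodinane, CH2Cl2, 0 °C → rt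
Reagents that add atoms: none
Why: Dess–Martin oxidation is essentially neutral, so the two α-stereocentres C2 and C8a of the new cyclopentanone should not epimerise.

Step 10
Reactants: 14 keto-lactone
Product: 15 (1R,2R,3aS,5S,8aS)-spiro-epoxide: 5-hydroxy-2,5-dimethyloctahydro-spiro[azulene-1,2'-oxirane]-3a-carboxylic acid 3a,5-lactone (major epimer drawn; oxygen on the concave face)
Conditions: Me3SI (1.5 equiv), n-BuLi (1.4 equiv), THF, −10 °C; then 14, → rt
Reagents that add atoms: trimethylsulfonium iodide C[S+](C)C.[I-]
Why: In this Corey–Chaykovsky epoxidation, the weakly basic sulfonium ylide should add to the ketone (not the hindered lactone) from the convex face faster than it enolises it, and the C1 configuration is irrelevant because step 13 planarises this carbon.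

Step 11
Reactants: 16 tetronic acid (4-hydroxyfuran-2(5H)-one)
Product: 17 5-oxo-2,5-dihydrofuran-3-yl trifluoromethanesulfonate
Conditions: Tf2O, iPr2NEt, CH2Cl2, −78 °C
Reagents that add atoms: triflic anhydride O=S(=O)(OS(=O)(=O)C(F)(F)F)C(F)(F)F
Why: O-sulfonylation of the vinylogous acid should give the β-triflyloxy butenolide, an activated partner for cross-coupling.

Step 12
Reactants: 17 5-oxo-2,5-dihydrofuran-3-yl trifluoromethanesulfonate; 18 tributyl(vinyl)stannane
Product: 19 4-ethenylfuran-2(5H)-one (β-vinylbutenolide)
Conditions: Pd(PPh3)4 (5 mol %), LiCl (3 equiv), THF, 60 °C; stored cold with BHT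
Reagents that add atoms: none
Why: Stille coupling of an electron-poor alkenyl triflate runs under neutral conditions, so the base-sensitive butenolide and the polymerisable diene should survive.

Step 13
Reactants: 15 spiro-epoxide; 19 4-ethenylfuran-2(5H)-one
Product: 22 (1R,2R,3aS,5S,8aR)-5-hydroxy-1-(hydroxymethyl)-2,5-dimethyl-1-[2-(5-oxo-2,5-dihydrofuran-3-yl)ethyl]decahydroazulene-3a-carboxylic acid 3a,5-lactone, via titanoxy radical 20 (not isolated), via deconjugated lactone 21 (not isolated)
Conditions: Cp2TiCl2 (2.5 equiv), Zn dust, THF, rt (green Cp2TiCl), added slowly to 15 + 19 (4 equiv) in THF, rt; aq NaH2PO4; then DBU (0.2 equiv), CH2Cl2, rt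
Reagents that add atoms: none
Why: Cp2TiCl binds the oxirane oxygen and cleaves the C1–O bond homolytically to the tertiary β-titanoxy radical 20 (Nugent–RajanBabu reductive epoxide opening), so both epoxide epimers converge on one planar radical. This nucleophilic radical adds intermolecularly to the unsubstituted vinyl terminus of 19, a Giese addition in the vinylogous 1,6-sense that is known for tertiary radicals and β-vinylbutenolide, and this forms the C1–CH2 bond. A second Cp2TiCl reduces the delocalised dienoyl radical to a titanium dienolate, protonation on work-up gives 22 together with its deconjugated isomer 21, and catalytic DBU funnels 21 into 22; no ring is closed in this step. The new quaternary stereocentre C1 is under substrate control: the concave face of the cis-fused core is screened by the cis C2-CH3, C8-H2 and C4-H2, so 19 should approach on the convex face anti to both vicinal substituents, placing the side chain trans to C2-CH3 and leaving CH2OH cis to it. The step needs tertiary over primary C–O homolysis (intrinsic radical stability) and attack at the terminal CH2 of the dienoate (the only unhindered acceptor position). It also needs addition to outrun H-abstraction and disproportionation, which the excess of 19, the slow dosing of Ti(III) and the slow capture of tertiary radicals by Cp2TiCl should secure, and the bridged lactone is inert to Ti(III).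

Step 14
Reactants: 22 butenolide alcohol
Product: 24 (1R,2R,3aS,5S,8aR)-5-hydroxy-1-[(3Z)-5-hydroxy-3-(hydroxymethyl)pent-3-en-1-yl]-1-(hydroxymethyl)-2,5-dimethyldecahydroazulene-3a-carboxylic acid 3a,5-lactone (CNP0216031.1), via lactol 23 (not isolated)
Conditions: DIBAL-H (2.2 equiv), CH2Cl2, −78 °C; MeOH; then CeCl3·7H2O, NaBH4, −78 → 0 °C; Rochelle salt
Reagents that add atoms: none
Why: After the free OH consumes one equivalent, DIBAL-H should add once to the unhindered butenolide carbonyl, whereas the bridged lactone (ester of a tertiary alcohol, carbonyl flanked on both faces by the substituents of quaternary C3a) should be left; Luche reduction of the lactol/hydroxy-enal equilibrium then gives the diol, with the Z geometry inherited from the ring.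

Compound list
1 | (3R)-3-methylhexanedioic acid | OC(=O)C[C@H](C)CCC(=O)O | starting material
2 | di-tert-butyl (3R)-3-methylhexanedioate | CC(C)(C)OC(=O)C[C@H](C)CCC(=O)OC(C)(C)C | intermediate
3 | tert-butyl (4R)-4-methyl-2-oxocyclopentane-1-carboxylate | C[C@@H]1CC(C(=O)OC(C)(C)C)C(=O)C1 | intermediate
4 | 3-bromo-2-methylprop-1-ene | C=C(C)CBr | starting material
5 | tert-butyl (1S,4R)-4-methyl-1-(2-methylprop-2-enyl)-2-oxocyclopentane-1-carboxylate | C[C@@H]1C[C@@](CC(C)=C)(C(=O)OC(C)(C)C)C(=O)C1 | intermediate
6 | tert-butyl (1S,4R)-4-methyl-1-(2-methylprop-2-enyl)-2-(trifluoromethylsulfonyloxy)cyclopent-2-ene-1-carboxylate | C[C@@H]1C[C@@](CC(C)=C)(C(=O)OC(C)(C)C)C(OS(=O)(=O)C(F)(F)F)=C1 | intermediate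
7 | but-3-enylmagnesium bromide | C=CCC[Mg]Br | starting material
8 | tert-butyl (1S,4R)-2-(but-3-enyl)-4-methyl-1-(2-methylprop-2-enyl)cyclopent-2-ene-1-carboxylate | C[C@@H]1C[C@@](CC(C)=C)(C(=O)OC(C)(C)C)C(CCC=C)=C1 | intermediate
9 | tert-butyl (2R,3aS)-2,5-dimethyl-3,4,7,8-tetrahydroazulene-3a(2H)-carboxylate | C[C@@H]1C[C@]2(C(=O)OC(C)(C)C)CC(C)=CCCC2=C1 | intermediate
10 | (2R,3aS)-2,5-dimethyl-3,4,7,8-tetrahydroazulene-3a(2H)-carboxylic acid (not isolated) | C[C@@H]1C[C@]2(C(=O)O)CC(C)=CCCC2=C1 | intermediate
11 | tricyclic ene-lactone, (2R,3aS,5S), C1=C8a | C[C@@H]1C[C@]23C[C@](C)(CCCC2=C1)OC3=O | intermediate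
12 | C1 alkylborane of 11, boron and H-8a on the convex face (not isolated) | C[C@@H]1C[C@]23C[C@](C)(CCC[C@@H]2[C@H]1B)OC3=O | intermediate
13 | (1S,2R,3aS,5S,8aS)-1-hydroxy lactone | C[C@@H]1C[C@]23C[C@](C)(CCC[C@@H]2[C@H]1O)OC3=O | intermediate
14 | (2R,3aS,5S,8aS)-1-oxo lactone | C[C@@H]1C[C@]23C[C@](C)(CCC[C@@H]2C1=O)OC3=O | intermediate
15 | (1R,2R,3aS,5S,8aS)-spiro[azulene-1,2'-oxirane] lactone (major epimer) | C[C@@H]1C[C@]23C[C@](C)(CCC[C@@H]2[C@@]14CO4)OC3=O | intermediate
16 | tetronic acid | OC1=CC(=O)OC1 | starting material
17 | 5-oxo-2,5-dihydrofuran-3-yl trifluoromethanesulfonate | O=C1C=C(OS(=O)(=O)C(F)(F)F)CO1 | intermediate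
18 | tributyl(vinyl)stannane | C=C[Sn](CCCC)(CCCC)CCCC | starting material
19 | 4-ethenylfuran-2(5H)-one | C=CC1=CC(=O)OC1 | intermediate
20 | tertiary C1 radical as its chlorotitanocene(IV) alkoxide (not isolated) | C[C@@H]1C[C@]23C[C@](C)(CCC[C@@H]2[C]1C[O-])OC3=O.[Cl-].[Ti+4].c1cc[cH-]c1.c1cc[cH-]c1 | intermediate
21 | 4-alkylidene-dihydrofuran-2(3H)-one isomer of 22 (not isolated, alkene geometry undefined) | C[C@@H]1C[C@]23C[C@](C)(CCC[C@@H]2[C@@]1(CO)CC=C4CC(=O)OC4)OC3=O | intermediate
22 | (1R,2R,3aS,5S,8aR)-butenolide alcohol | C[C@@H]1C[C@]23C[C@](C)(CCC[C@@H]2[C@@]1(CO)CCC4=CC(=O)OC4)OC3=O | intermediate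
23 | side-chain 2,5-dihydrofuran-2-ol (lactol, anomers, not isolated) | C[C@@H]1C[C@]23C[C@](C)(CCC[C@@H]2[C@@]1(CO)CCC4=CC(O)OC4)OC3=O | intermediate
24 | CNP0216031.1, (1R,2R,3aS,5S,8aR), (3Z) side chain | C[C@@H]1C[C@]23C[C@](C)(CCC[C@@H]2[C@@]1(CO)CC/C(=C/CO)CO)OC3=O | target

Total step count: 14. Longest linear sequence: 12 (steps 1–10, 13, 14).

Steps most likely to fail

Step 13. Several processes could compete with C–C bond formation. The tertiary radical may be quenched early by hydrogen abstraction from THF, or it may disproportionate under Ti(III) to an allylic alcohol. Ti(III) may oligomerise the dienoate acceptor reductively, or facial selectivity may erode. The fallback sets out from ketone 14 and generates the same radical by photoredox decarboxylation. (Methoxymethoxy)methyllithium, made from tributyl[(methoxymethoxy)methyl]stannane and n-BuLi (CeCl3 if enolisation interferes), should add from the convex face to give the tertiary alcohol MOM ether F1. Methyl chlorooxoacetate with DMAP and Et3N gives the mixed methyl oxalate F2, and aqueous CsOH gives the cesium oxalate F3. Blue-light irradiation of F3 with an iridium photocatalyst in wet DME/DMF in the presence of 19, followed by catalytic DBU, should give the coupled MOM ether F4; this tertiary-oxalate coupling is known for exactly this acceptor. Acidic removal of the MOM group (aq HCl, THF) returns to the route at 22.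

Step 14. Hydride may attack the bridged lactone, or the lactol may aromatise to a furan during the quench. The fallback sets out from 22 and replaces hydride discrimination by acyl-transfer discrimination. Dimethylaluminium ethanethiolate (AlMe3, EtSH, CH2Cl2, 0 °C) should open only the unhindered butenolide to the S-ethyl (Z)-hydroxy thioester F5. F5 is used at once in a Fukuyama reduction (Et3SiH, Pd/C, acetone), which cannot reduce lactones. The resulting hydroxy-enal closes to lactol 23, where the route is rejoined, and the Luche reduction of step 14 then gives 24.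

Step 3. Facial selectivity may be poor if catalyst and substrate are mismatched, or O-alkylation may compete. The fallback sets out from 3 and uses a stoichiometric covalent auxiliary. Condensation with L-valine tert-butyl ester (cat. BF3·OEt2, benzene, water removal) gives the chiral enamino ester F6. Lithiation with LDA in toluene and alkylation with 4 gives the alkylated imine F7, and the choice of external ligand (HMPA or THF) selects the enolate face. Mild aqueous acid hydrolysis returns to the route at 5.

Further compounds
F1 | step 13 | (1R,2R,3aS,5S,8aS)-1-hydroxy-1-[(methoxymethoxy)methyl] lactone | C[C@@H]1C[C@]23C[C@](C)(CCC[C@@H]2[C@@]1(O)COCOC)OC3=O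
F2 | step 13 | methyl oxalate of F1 | C[C@@H]1C[C@]23C[C@](C)(CCC[C@@H]2[C@@]1(OC(=O)C(=O)OC)COCOC)OC3=O
F3 | step 13 | cesium oxalate of F1 | C[C@@H]1C[C@]23C[C@](C)(CCC[C@@H]2[C@@]1(OC(=O)C(=O)[O-])COCOC)OC3=O.[Cs+]
F4 | step 13 | MOM ether of 22 | C[C@@H]1C[C@]23C[C@](C)(CCC[C@@H]2[C@@]1(COCOC)CCC4=CC(=O)OC4)OC3=O
F5 | step 14 | S-ethyl (Z)-thioester from ring-opening of the butenolide of 22 | C[C@@H]1C[C@]23C[C@](C)(CCC[C@@H]2[C@@]1(CO)CC/C(=C/C(=O)SCC)CO)OC3=O
F6 | step 3 | enamino ester of 3 with L-valine tert-butyl ester | C[C@@H]1CC(C(=O)OC(C)(C)C)=C(N[C@@H](C(C)C)C(=O)OC(C)(C)C)C1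
F7 | step 3 | methallylated ketimine | C[C@@H]1C[C@@](CC(C)=C)(C(=O)OC(C)(C)C)C(=N[C@@H](C(C)C)C(=O)OC(C)(C)C)C1
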